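**Retrosynthetic overview**

1. Target ⇐ aryl silyl ether cleavage ⇐ Markovnikov hydration of one exocyclic methylene, relayed by the neighbouring aroyloxy group (sets the tertiary carbinol) ⇐ enantioselective mono-aroylation of a meso 5,9-dimethylidenecyclodecane-1,3-diol (fixes the three contiguous stereocentres).
2. Meso diol ⇐ syn-1,3-reduction of a racemic β-hydroxy cyclodecanone ⇐ Grob fragmentation of a cis-fused hydroazulene 1,3-diol monomesylate; this is the key ring expansion (five- plus seven-membered rings → ten-membered ring) and it creates the second exocyclic methylene.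
3. Hydroazulene ⇐ carbonyl-ene closure of the seven-membered ring onto a cyclopentanone β-keto ester ⇐ C-alkylation with 5-bromo-2-methylpent-1-ene ⇐ Dieckmann cyclisation of the anti-aldol adduct of methyl 3-methylbutanoate and methyl 4-oxobutanoate.
4. Ring order: cyclopentane (Dieckmann) → cycloheptane (ene) → cyclodecane (Grob); the aroyl unit is built from 4-iodophenol and CO2.

Assumption: racemic intermediates are written as one enantiomer with the relative configuration shown (RS descriptors); the meso diol is achiral, and absolute configuration enters at the mono-aroylation.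

**Route**

Step 1
Reactants: 1 methyl 3-methylbutanoate; 2 methyl 4-oxobutanoate
Product: 3 dimethyl (2RS,3RS)-3-hydroxy-2-(propan-2-yl)hexanedioate (anti aldol, racemic)
Conditions: Cy2BOTf, Et3N, CH2Cl2, −78 °C; 2, −78 → 0 °C; H2O2, pH 7 buffer, MeOH
Reagents that add atoms: none
Why: Anti-selective boron aldol addition: Cy2BOTf/Et3N gives the E(O) boron enolate of the ester, whose chair Zimmerman–Traxler transition state with the aldehyde sets the 2,3-anti pair (racemic), the ester of 2 being untouched.

Step 2
Reactants: 3 dimethyl (2RS,3RS)-3-hydroxy-2-(propan-2-yl)hexanedioate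
Product: 4 dimethyl (2RS,3RS)-2-(propan-2-yl)-3-[(triethylsilyl)oxy]hexanedioate
Conditions: TESCl, imidazole, DMF, 0 °C → rt (crude 3 used at once)
Reagents that add atoms: chlorotriethylsilane (TESCl), CC[Si](CC)(CC)Cl
Why: Silyl ether formation blocks γ-lactonisation of the hydroxy diester and protects the carbinol from retro-aldol and elimination in the basic steps that follow.

Step 3
Reactants: 4 dimethyl (2RS,3RS)-2-(propan-2-yl)-3-[(triethylsilyl)oxy]hexanedioate
Product: 5 methyl (3RS,4RS)-2-oxo-3-(propan-2-yl)-4-[(triethylsilyl)oxy]cyclopentane-1-carboxylate (isopropyl and silyloxy cis; C-1 epimerisable)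
Conditions: NaHMDS (2.1 equiv), THF, −78 → −20 °C; AcOH
Reagents that add atoms: none
Why: Dieckmann condensation: the unhindered CH2CO2Me is deprotonated kinetically and attacks the other ester to close the five-membered ring, the product being held as its β-keto ester enolate so the two stereocentres are not touched (the anti aldol pair becomes the 3,4-cis pair on the ring).

Step 4
Reactants: 5 methyl (3RS,4RS)-2-oxo-3-(propan-2-yl)-4-[(triethylsilyl)oxy]cyclopentane-1-carboxylate; 6 5-bromo-2-methylpent-1-ene
Product: 7 methyl (3RS,4RS)-1-(4-methylpent-4-en-1-yl)-2-oxo-3-(propan-2-yl)-4-[(triethylsilyl)oxy]cyclopentane-1-carboxylate (both C-1 epimers)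
Conditions: NaH (1.05 equiv), DMF, 0 °C; 6, NaI (cat.), rt
Reagents that add atoms: none
Why: SN2 C-alkylation of the β-keto ester sodium enolate builds the quaternary C-1; its configuration is irrelevant because this carbon becomes sp2 in step 7, and no base is left over to epimerise C-3.

Step 5
Reactants: 7 methyl (3RS,4RS)-1-(4-methylpent-4-en-1-yl)-2-oxo-3-(propan-2-yl)-4-[(triethylsilyl)oxy]cyclopentane-1-carboxylate
Product: 8 methyl (2RS,3RS)-3a-hydroxy-5-methylidene-3-(propan-2-yl)-2-[(triethylsilyl)oxy]decahydroazulene-8a-carboxylate (cis-fused; both fusion diastereomers)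
Conditions: Me2AlCl (2 equiv), CH2Cl2, −78 → 0 °C
Reagents that add atoms: none
Why: Type-two intramolecular carbonyl-ene reaction: Me2AlCl chelates the β-keto ester, the terminal CH2 of the 1,1-disubstituted alkene adds to the activated ketone and an allylic methyl hydrogen passes to oxygen, closing the seven-membered ring cis-fused and leaving an exocyclic methylene.

Step 6
Reactants: 8 methyl (2RS,3RS)-3a-hydroxy-5-methylidene-3-(propan-2-yl)-2-[(triethylsilyl)oxy]decahydroazulene-8a-carboxylate
Product: 9 (2RS,3RS)-8a-(hydroxymethyl)-5-methylidene-3-(propan-2-yl)-2-[(triethylsilyl)oxy]decahydroazulen-3a-ol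
Conditions: LiAlH4, THF, 0 °C
Reagents that add atoms: none
Why: Hydride reduction of the ester to the primary alcohol; the tertiary alcohol, silyl ether and alkene are inert to LiAlH4.

Step 7
Reactants: 9 (2RS,3RS)-8a-(hydroxymethyl)-5-methylidene-3-(propan-2-yl)-2-[(triethylsilyl)oxy]decahydroazulen-3a-ol
Product: 12 (2RS,3RS)-3-hydroxy-5,9-dimethylidene-2-(propan-2-yl)cyclodecan-1-one, via hydroazulenylmethyl mesylate 10 (not isolated), via silyloxy cyclodecanone 11 (not isolated)
Conditions: MsCl, Et3N, CH2Cl2, 0 °C; KHMDS (1.05 equiv), THF, −78 → 0 °C; HF·pyridine, THF, 0 °C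
Reagents that add atoms: none
Why: Grob (Wharton-type) fragmentation as the ring expansion: after selective mesylation of the primary alcohol, the tertiary potassium alkoxide pushes, the C3a–C8a ring-fusion bond (antiperiplanar to the freely rotating CH2–OMs bond) breaks and mesylate leaves, so the five- and seven-membered rings open to the ten-membered ketone with a second exocyclic methylene, and HF·pyridine then frees the β-hydroxyl without retro-aldol.

Step 8
Reactants: 12 (2RS,3RS)-3-hydroxy-5,9-dimethylidene-2-(propan-2-yl)cyclodecan-1-one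
Product: 13 (1R,2s,3S)-5,9-dimethylidene-2-(propan-2-yl)cyclodecane-1,3-diol (meso)
Conditions: Et2BOMe, THF/MeOH 4:1, −78 °C; NaBH4; MeOH co-evaporation
Reagents that add atoms: none
Why: Narasaka–Prasad reduction: the boron chelate of the β-hydroxy ketone takes external hydride axially to give the syn-1,3-diol, which with the anti aldol pair makes the anti,anti triad, and both enantiomers of racemic 12 converge on the one achiral meso diol.

Step 9
Reactants: 14 4-iodophenol
Product: 15 tert-butyl(4-iodophenoxy)dimethylsilane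
Conditions: TBSCl, imidazole, DMF, rt
Reagents that add atoms: tert-butylchlorodimethylsilane (TBSCl), CC(C)(C)[Si](C)(C)Cl
Why: Silylation of the phenol so that neither the aryl Grignard reagent nor the later acyl chloride is quenched or self-acylated.

Step 10
Reactants: 15 tert-butyl(4-iodophenoxy)dimethylsilane; 16 carbon dioxide
Product: 18 4-[(tert-butyldimethylsilyl)oxy]benzoic acid, via arylmagnesium chloride 17 (not isolated)
Conditions: iPrMgCl·LiCl, THF, −20 °C; CO2, −20 °C → rt; aq. citric acid
Reagents that add atoms: none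
Why: Iodine–magnesium exchange followed by carboxylation of the aryl Grignard reagent gives the benzoic acid.

Step 11
Reactants: 13 (1R,2s,3S)-5,9-dimethylidene-2-(propan-2-yl)cyclodecane-1,3-diol; 18 4-[(tert-butyldimethylsilyl)oxy]benzoic acid
Product: 20 (1R,2S,3S)-3-hydroxy-5,9-dimethylidene-2-(propan-2-yl)cyclodecyl 4-[(tert-butyldimethylsilyl)oxy]benzoate, via aroyl chloride 19 (not isolated)
Conditions: (COCl)2, DMF (cat.), CH2Cl2, 0 °C → rt, evaporate; 13, Cu(OTf)2 (5 mol %), (S,S)-Ph-BOX (6 mol %), iPr2NEt, CH2Cl2, −40 °C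
Reagents that add atoms: none
Why: Enantioselective desymmetrising mono-acylation of a meso diol (copper–bis(oxazoline)-catalysed monobenzoylation type): the syn-1,3-diol chelates the chiral copper Lewis acid, which activates one enantiotopic hydroxyl, and acylation of the 1R hydroxyl fixes C-1, C-2 and C-3 of the target at once (the ligand antipode is chosen for this sense, and a cold base-free work-up avoids 1,3-acyl migration, which would racemise).

Step 12
Reactants: 20 (1R,2S,3S)-3-hydroxy-5,9-dimethylidene-2-(propan-2-yl)cyclodecyl 4-[(tert-butyldimethylsilyl)oxy]benzoate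
Product: 21 (1R,2S,3S,9R)-3,9-dihydroxy-9-methyl-5-methylidene-2-(propan-2-yl)cyclodecyl 4-[(tert-butyldimethylsilyl)oxy]benzoate
Conditions: Co(salen), i.e. Co(C16H14N2O2) (5 mol %), N-fluoro-2,4,6-trimethylpyridinium triflate (1.3 equiv), PhSiH3 (1.3 equiv), acetone, 0 °C; then H2O, NaHCO3
Reagents that add atoms: water, O
Why: Proposed new method: aroyloxy-relayed radical-polar-crossover hydration — the cobalt hydride formed from Co(salen), the N-fluoropyridinium oxidant and PhSiH3 transfers a hydrogen atom reversibly to the CH2 terminus of either methylidene, but only the tertiary C-9 centre, once oxidised through its alkylcobalt, is captured by the carbonyl oxygen of the neighbouring C-1 aroyloxy group as a six-membered 2-aryl-1,3-dioxan-2-ylium ion (the C-5 centre would need a four-membered oxetane closure and reverts to alkene), the ten-membered ring can span positions 4 and 6 of that dioxane only cis so the new C–O bond is 1,3-syn to the C-1 oxygen (9R), and aqueous bicarbonate opens the ortho-acid to the tertiary alcohol with the ester left on the secondary oxygen; the closest known chemistry is Mukaiyama hydration and cobalt-salen hydrogen-atom-transfer hydroalkoxylation and hydroacyloxylation of unactivated alkenes, combined with neighbouring-acyloxy (Woodward–Prévost-type) participation.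

Step 13
Reactants: 21 (1R,2S,3S,9R)-3,9-dihydroxy-9-methyl-5-methylidene-2-(propan-2-yl)cyclodecyl 4-[(tert-butyldimethylsilyl)oxy]benzoate
Product: 22 (1R,2S,3S,9R)-3,9-dihydroxy-9-methyl-5-methylidene-2-(propan-2-yl)cyclodecyl 4-hydroxybenzoate (CNP0293401.1)
Conditions: TBAF, AcOH (1:1), THF, 0 °C
Reagents that add atoms: none
Why: Fluoride cleavage of the aryl silyl ether, buffered with acetic acid so that the ester neither migrates nor hydrolyses, gives the target.

**Compound list**

1 | methyl 3-methylbutanoate | COC(=O)CC(C)C | starting material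
2 | methyl 4-oxobutanoate | COC(=O)CCC=O | starting material
3 | dimethyl (2RS,3RS)-3-hydroxy-2-(propan-2-yl)hexanedioate | COC(=O)[C@@H](C(C)C)[C@@H](O)CCC(=O)OC | intermediate
4 | dimethyl (2RS,3RS)-2-(propan-2-yl)-3-[(triethylsilyl)oxy]hexanedioate | COC(=O)[C@@H](C(C)C)[C@@H](O[Si](CC)(CC)CC)CCC(=O)OC | intermediate
5 | methyl (3RS,4RS)-2-oxo-3-(propan-2-yl)-4-[(triethylsilyl)oxy]cyclopentane-1-carboxylate | COC(=O)C1C(=O)[C@@H](C(C)C)[C@@H](O[Si](CC)(CC)CC)C1 | intermediate
6 | 5-bromo-2-methylpent-1-ene | C=C(C)CCCBr | starting material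
7 | methyl (3RS,4RS)-1-(4-methylpent-4-en-1-yl)-2-oxo-3-(propan-2-yl)-4-[(triethylsilyl)oxy]cyclopentane-1-carboxylate | COC(=O)C1(CCCC(C)=C)C(=O)[C@@H](C(C)C)[C@@H](O[Si](CC)(CC)CC)C1 | intermediate
8 | methyl (2RS,3RS)-3a-hydroxy-5-methylidene-3-(propan-2-yl)-2-[(triethylsilyl)oxy]decahydroazulene-8a-carboxylate (cis-fused) | COC(=O)C12CCCC(=C)CC1(O)[C@@H](C(C)C)[C@@H](O[Si](CC)(CC)CC)C2 | intermediate
9 | (2RS,3RS)-8a-(hydroxymethyl)-5-methylidene-3-(propan-2-yl)-2-[(triethylsilyl)oxy]decahydroazulen-3a-ol | OCC12CCCC(=C)CC1(O)[C@@H](C(C)C)[C@@H](O[Si](CC)(CC)CC)C2 | intermediate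
10 | [(2RS,3RS)-3a-hydroxy-5-methylidene-3-(propan-2-yl)-2-[(triethylsilyl)oxy]decahydroazulen-8a-yl]methyl methanesulfonate | CS(=O)(=O)OCC12CCCC(=C)CC1(O)[C@@H](C(C)C)[C@@H](O[Si](CC)(CC)CC)C2 | intermediate
11 | (2RS,3RS)-5,9-dimethylidene-2-(propan-2-yl)-3-[(triethylsilyl)oxy]cyclodecan-1-one | C=C1CCCC(=C)CC(=O)[C@@H](C(C)C)[C@@H](O[Si](CC)(CC)CC)C1 | intermediate
12 | (2RS,3RS)-3-hydroxy-5,9-dimethylidene-2-(propan-2-yl)cyclodecan-1-one | C=C1CCCC(=C)CC(=O)[C@@H](C(C)C)[C@@H](O)C1 | intermediate
13 | (1R,2s,3S)-5,9-dimethylidene-2-(propan-2-yl)cyclodecane-1,3-diol (meso) | C=C1CCCC(=C)C[C@@H](O)[C@@H](C(C)C)[C@@H](O)C1 | intermediate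
14 | 4-iodophenol | Oc1ccc(I)cc1 | starting material
15 | tert-butyl(4-iodophenoxy)dimethylsilane | CC(C)(C)[Si](C)(C)Oc1ccc(I)cc1 | intermediate
16 | carbon dioxide | O=C=O | starting material
17 | {4-[(tert-butyldimethylsilyl)oxy]phenyl}magnesium chloride | CC(C)(C)[Si](C)(C)Oc1ccc([Mg]Cl)cc1 | intermediate
18 | 4-[(tert-butyldimethylsilyl)oxy]benzoic acid | CC(C)(C)[Si](C)(C)Oc1ccc(cc1)C(=O)O | intermediate
19 | 4-[(tert-butyldimethylsilyl)oxy]benzoyl chloride | CC(C)(C)[Si](C)(C)Oc1ccc(cc1)C(=O)Cl | intermediate
20 | (1R,2S,3S)-3-hydroxy-5,9-dimethylidene-2-(propan-2-yl)cyclodecyl 4-[(tert-butyldimethylsilyl)oxy]benzoate | C=C1CCCC(=C)C[C@@H](OC(=O)c2ccc(O[Si](C)(C)C(C)(C)C)cc2)[C@@H](C(C)C)[C@@H](O)C1 | intermediate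
21 | (1R,2S,3S,9R)-3,9-dihydroxy-9-methyl-5-methylidene-2-(propan-2-yl)cyclodecyl 4-[(tert-butyldimethylsilyl)oxy]benzoate | C=C1CCC[C@@](C)(O)C[C@@H](OC(=O)c2ccc(O[Si](C)(C)C(C)(C)C)cc2)[C@@H](C(C)C)[C@@H](O)C1 | intermediate
22 | (1R,2S,3S,9R)-3,9-dihydroxy-9-methyl-5-methylidene-2-(propan-2-yl)cyclodecyl 4-hydroxybenzoate | C=C1CCC[C@@](C)(O)C[C@@H](OC(=O)c2ccc(O)cc2)[C@@H](C(C)C)[C@@H](O)C1 | target

**Step count and risks**

Total step count: 13. Longest linear sequence: 11 steps (steps 1–8 and 11–13); steps 9–10 make the aroyl component.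

Three steps most likely to fail:

Step 12 (the new reaction). Risks are hydrogen-atom transfer at the wrong methylidene followed by alkene isomerisation, oxetane formation with the free hydroxyl, or transannular capture of the tertiary centre. Fallback with known chemistry, from 20 back to 21: NIS in wet MeCN with NaHCO3 at −20 °C forms the iodonium ion of the 9-methylidene, which the neighbouring aroyloxy group opens at the tertiary carbon through the same cis-bridged dioxanylium ion. Hydrolysis gives (1R,2S,3S,9R)-3,9-dihydroxy-9-(iodomethyl)-5-methylidene-2-(propan-2-yl)cyclodecyl 4-[(tert-butyldimethylsilyl)oxy]benzoate F3. Radical deiodination with Bu3SnH and AIBN in toluene at 80 °C then gives 21.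

Step 11 (enantio-determining desymmetrisation of a hindered macrocyclic diol). Risks are low selectivity, diacylation, or the wrong sense. Fallback, from 18 (with 13) back to 20: Pd(OAc)2-catalysed transvinylation of 18 with vinyl acetate gives ethenyl 4-[(tert-butyldimethylsilyl)oxy]benzoate F2. Candida antarctica lipase B in MTBE then transfers the aroyl group from F2 to the R-configured carbinol of 13 (Kazlauskas preference: large group CH(iPr), medium group CH2) to give 20.

Step 5 (ene closure of a seven-membered ring onto a hindered ketone). Risks are no reaction, chloride capture, or hydrogen transfer from the ring CH2. Fallback, from 7 back to 8: selenium-catalysed ene-type allylic chlorination (NCS, PhSeCl cat., CH2Cl2) converts the isopropenyl end into a 2-(chloromethyl)allyl unit, giving methyl (3RS,4RS)-1-[4-(chloromethyl)pent-4-en-1-yl]-2-oxo-3-(propan-2-yl)-4-[(triethylsilyl)oxy]cyclopentane-1-carboxylate F1. Nozaki–Hiyama allylation of the ring ketone (CrCl2, LiI cat., THF) then closes the seven-membered ring to 8.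

Further compounds
F1 | step 5 | methyl (3RS,4RS)-1-[4-(chloromethyl)pent-4-en-1-yl]-2-oxo-3-(propan-2-yl)-4-[(triethylsilyl)oxy]cyclopentane-1-carboxylate | COC(=O)C1(CCCC(=C)CCl)C(=O)[C@@H](C(C)C)[C@@H](O[Si](CC)(CC)CC)C1
F2 | step 11 | ethenyl 4-[(tert-butyldimethylsilyl)oxy]benzoate | C=COC(=O)c1ccc(O[Si](C)(C)C(C)(C)C)cc1
F3 | step 12 | (1R,2S,3S,9R)-3,9-dihydroxy-9-(iodomethyl)-5-methylidene-2-(propan-2-yl)cyclodecyl 4-[(tert-butyldimethylsilyl)oxy]benzoate | C=C1CCC[C@@](CI)(O)C[C@@H](OC(=O)c2ccc(O[Si](C)(C)C(C)(C)C)cc2)[C@@H](C(C)C)[C@@H](O)C1
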